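Ring A is cut at C1–C2 and C5–C6, where C1 carries the methylene bridge, C2 and C6 the hydroxyls, C3 the benzoyl group and C4 the prenyl ether. One thermal benzannulation of 3-prenyloxycyclobutenone with a triisopropylsiloxyalkyne builds ring A and delivers its three alternating oxygens already differentiated: O4 as prenyl ether, O6 as silyl ether, O2 as free phenol, which then steers benzoylation to C3. The alkyne partner is C-propargylated filicinic acid (ring B), masked as a bis(methyl enol ether) and oxidised at the alkyne terminus to the siloxyalkyne. The feature exploited is the 1,3,5-oxygen pattern around C1 of ring A.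

Key step: step 7

Assumption: double O-methylation of the propargylated trione is taken to leave the ring B carbonyl on the crowded carbon between the gem-dimethyl carbon and the bridge-bearing carbon; any other bis(enol ether) is only a protecting-group isomer with the same skeleton, which would react alike and converge at the hydrolysis.

Step 1
Reactants: 1 2',4',6'-trihydroxyacetophenone
Product: 2 acetylfilicinic acid (2-acetyl-3,5-dihydroxy-4,4-dimethylcyclohexa-2,5-dien-1-one)
Conditions: MeI (2.2 equiv), NaOMe, MeOH, 0 °C to rt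
Reagents that add atoms: iodomethane CI
Why: Dearomatising double C-methylation of the acylphloroglucinol polyanion at one free ring carbon is the standard entry to acylfilicinic acids; no stereocentre is formed.

Step 2
Reactants: 2 acetylfilicinic acid
Product: 3 filicinic acid (3,5-dihydroxy-4,4-dimethylcyclohexa-2,5-dien-1-one)
Conditions: 6 M aq. HCl, reflux
Reagents that add atoms: none
Why: Acid-promoted retro-Claisen (retro-Friedel–Crafts) loss of the exocyclic acetyl group from the β-triketone should free the second ring CH position.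

Step 3
Reactants: 3 filicinic acid; 4 propargyl bromide
Product: 5 propargylfilicinic acid (3,5-dihydroxy-4,4-dimethyl-2-(prop-2-yn-1-yl)cyclohexa-2,5-dien-1-one)
Conditions: KOH (1 equiv), H2O/MeOH, 4 as limiting reagent, rt to 40 °C
Reagents that add atoms: none
Why: C-alkylation of a cyclic β-dicarbonyl enolate by a soft propargylic halide in protic medium; the two nucleophilic carbons of 3 are equivalent and a deficit of halide should limit double alkylation.

Step 4
Reactants: 5 propargylfilicinic acid
Product: 6 3,5-dimethoxy-6,6-dimethyl-2-(prop-2-yn-1-yl)cyclohexa-2,4-dien-1-one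
Conditions: Me2SO4, K2CO3, acetone, rt to 40 °C
Reagents that add atoms: dimethyl sulfate COS(=O)(=O)OC
Why: Double O-alkylation of the trione enolates by the hard electrophile dimethyl sulfate (vinylogous ester formation) should methylate the two less crowded oxygens and remove all acidic protons of ring B.

Step 5
Reactants: 6 3,5-dimethoxy-6,6-dimethyl-2-(prop-2-yn-1-yl)cyclohexa-2,4-dien-1-one
Product: 9 3,5-dimethoxy-6,6-dimethyl-2-[3-(triisopropylsilyloxy)prop-2-yn-1-yl]cyclohexa-2,4-dien-1-one, via lithium acetylide 7 (not isolated), via lithium ynolate 8 (not isolated)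
Conditions: t-BuOOH, LiN(SiMe3)2 (2.2 equiv), THF, −78 to 0 °C; then i-Pr3SiOTf, −78 °C
Reagents that add atoms: tert-butyl hydroperoxide CC(C)(C)OO; triisopropylsilyl triflate CC(C)[Si](C(C)C)(C(C)C)OS(=O)(=O)C(F)(F)F
Why: Julia oxidation of the lithium acetylide by LiOOt-Bu gives the ynolate, which the bulky silyl triflate traps on oxygen; the amide base is non-nucleophilic and the ring B carbonyl is flanked on both sides and deactivated by two methoxy donors.

Step 6
Reactants: 10 3-ethoxycyclobut-2-en-1-one; 11 prenol (3-methylbut-2-en-1-ol)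
Product: 12 3-(3-methylbut-2-enyloxy)cyclobut-2-en-1-one
Conditions: pyridinium p-toluenesulfonate (cat.), toluene, 40 °C, reduced pressure (EtOH removed)
Reagents that add atoms: none
Why: Acid-catalysed alkoxy exchange of a vinylogous ester (addition–elimination through the mixed ketal) should be driven to the prenyl ether by removal of ethanol.

Step 7
Reactants: 9 3,5-dimethoxy-6,6-dimethyl-2-[3-(triisopropylsilyloxy)prop-2-yn-1-yl]cyclohexa-2,4-dien-1-one; 12 3-(3-methylbut-2-enyloxy)cyclobut-2-en-1-one
Product: 17 2-[(2,4-dimethoxy-5,5-dimethyl-6-oxocyclohexa-1,3-dien-1-yl)methyl]-5-(3-methylbut-2-enyloxy)-3-(triisopropylsilyloxy)phenol, via vinylketene 13 (not isolated), via vinylcyclobutenone adduct 14 (not isolated), via dienylketene 15 (not isolated), via cyclohexadienone tautomer 16 (not isolated)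
Conditions: toluene, 80 °C then 110 °C, argon (12 in slight excess)
Reagents that add atoms: none
Why: Heating opens 12 by four-electron electrocyclic ring opening to vinylketene 13, which adds to the siloxyalkyne in a regioselective [2+2] cycloaddition to give 4-vinylcyclobutenone 14 (new ring A bonds C1–C2 and C5–C6). A second four-electron ring opening gives dienylketene 15, whose thermal six-electron disrotatory electrocyclisation re-forms the C2–C3 bond and closes ring A as cyclohexadienone 16; tautomerisation then gives phenol 17. The closest known reaction type is the Danheiser benzannulation of cyclobutenones with trialkylsiloxyalkynes. No stereocentre survives, because the sp3 carbon of 14 and of 16 is lost on aromatisation. The selectivity needed is the orientation of the alkyne, secured by the siloxy donor, which makes the alkyl-bearing alkyne carbon the nucleophile that bonds to the ketene carbonyl carbon and so places the bridge between O2 and O6. The prenyl enol ether of 12 is a vinylogous ester and the annulation temperature should stay below that of its [3,3] shift, while the hindered ring B dienone is a spectator.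

Step 8
Reactants: 17 2-[(2,4-dimethoxy-5,5-dimethyl-6-oxocyclohexa-1,3-dien-1-yl)methyl]-5-(3-methylbut-2-enyloxy)-3-(triisopropylsilyloxy)phenol; 18 benzoyl chloride
Product: 20 [2-hydroxy-3-[(2,4-dimethoxy-5,5-dimethyl-6-oxocyclohexa-1,3-dien-1-yl)methyl]-6-(3-methylbut-2-enyloxy)-4-(triisopropylsilyloxy)phenyl](phenyl)methanone, via bromomagnesium phenoxide 19 (not isolated)
Conditions: EtMgBr (1.0 equiv), Et2O/toluene, 0 °C; then 18, toluene, rt to 50 °C; aq. NH4Cl
Reagents that add atoms: none
Why: Chelation-controlled ortho C-acylation of a bromomagnesium phenoxide by an acid chloride (magnesium-directed Friedel–Crafts acylation) should place the benzoyl group on C3, the only free ortho carbon, the para carbon being shielded by the silyl ether.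

Step 9
Reactants: 20 [2-hydroxy-3-[(2,4-dimethoxy-5,5-dimethyl-6-oxocyclohexa-1,3-dien-1-yl)methyl]-6-(3-methylbut-2-enyloxy)-4-(triisopropylsilyloxy)phenyl](phenyl)methanone
Product: 21 [2-hydroxy-3-[(2,4-dihydroxy-3,3-dimethyl-6-oxocyclohexa-1,4-dien-1-yl)methyl]-6-(3-methylbut-2-enyloxy)-4-(triisopropylsilyloxy)phenyl](phenyl)methanone
Conditions: 1 M HCl, THF, rt
Reagents that add atoms: water O
Why: Acid-catalysed hydrolysis of the two vinylogous methyl esters (enol ether hydrolysis) should be mild enough to spare the aryl prenyl ether and the aryl silyl ether.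

Step 10
Reactants: 21 [2-hydroxy-3-[(2,4-dihydroxy-3,3-dimethyl-6-oxocyclohexa-1,4-dien-1-yl)methyl]-6-(3-methylbut-2-enyloxy)-4-(triisopropylsilyloxy)phenyl](phenyl)methanone; 22 isobutyric acid
Product: 24 6-O-triisopropylsilyl sarothralin, via enol isobutyrate 23 (not isolated)
Conditions: N,N'-dicyclohexylcarbodiimide, 4-(dimethylamino)pyridine, CH2Cl2, 0 °C to rt
Reagents that add atoms: none
Why: Carbodiimide-mediated C-acylation of a cyclic β-dicarbonyl, in which O-acylation to 23 is followed by a 4-(dimethylamino)pyridine-mediated O-to-C acyl shift to the only hydrogen-bearing ring B carbon; the one free phenol is chelated to the benzoyl group and flanked on both sides, so it should not compete.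

Step 11
Reactants: 24 6-O-triisopropylsilyl sarothralin
Product: 25 sarothralin
Conditions: Bu4NF, AcOH, THF, 0 °C to rt
Reagents that add atoms: none
Why: Fluoride cleavage of an aryl silyl ether, buffered by acetic acid so that the acidic β-triketone and the phenols are not exposed to strong base.

Compound list
1 | 2',4',6'-trihydroxyacetophenone | CC(=O)c1c(O)cc(O)cc1O | starting material
2 | acetylfilicinic acid (2-acetyl-3,5-dihydroxy-4,4-dimethylcyclohexa-2,5-dien-1-one) | CC(=O)C1=C(O)C(C)(C)C(O)=CC1=O | intermediate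
3 | filicinic acid (3,5-dihydroxy-4,4-dimethylcyclohexa-2,5-dien-1-one) | CC1(C)C(O)=CC(=O)C=C1O | intermediate
4 | propargyl bromide | C#CCBr | starting material
5 | propargylfilicinic acid (3,5-dihydroxy-4,4-dimethyl-2-(prop-2-yn-1-yl)cyclohexa-2,5-dien-1-one) | C#CCC1=C(O)C(C)(C)C(O)=CC1=O | intermediate
6 | 3,5-dimethoxy-6,6-dimethyl-2-(prop-2-yn-1-yl)cyclohexa-2,4-dien-1-one | C#CCC1=C(OC)C=C(OC)C(C)(C)C1=O | intermediate
7 | lithium acetylide of 6 | [Li]C#CCC1=C(OC)C=C(OC)C(C)(C)C1=O | intermediate
8 | lithium ynolate (lithium 3-(2,4-dimethoxy-5,5-dimethyl-6-oxocyclohexa-1,3-dien-1-yl)prop-1-yn-1-olate) | [Li]OC#CCC1=C(OC)C=C(OC)C(C)(C)C1=O | intermediate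
9 | 3,5-dimethoxy-6,6-dimethyl-2-[3-(triisopropylsilyloxy)prop-2-yn-1-yl]cyclohexa-2,4-dien-1-one (siloxyalkyne) | CC(C)[Si](C(C)C)(C(C)C)OC#CCC1=C(OC)C=C(OC)C(C)(C)C1=O | intermediate
10 | 3-ethoxycyclobut-2-en-1-one | CCOC1=CC(=O)C1 | starting material
11 | prenol (3-methylbut-2-en-1-ol) | CC(C)=CCO | starting material
12 | 3-(3-methylbut-2-enyloxy)cyclobut-2-en-1-one | O=C1C=C(OCC=C(C)C)C1 | intermediate
13 | vinylketene, 3-(3-methylbut-2-enyloxy)buta-1,3-dien-1-one | C=C(OCC=C(C)C)C=C=O | intermediate
14 | vinylcyclobutenone adduct, racemic 2-[(2,4-dimethoxy-5,5-dimethyl-6-oxocyclohexa-1,3-dien-1-yl)methyl]-4-[1-(3-methylbut-2-enyloxy)vinyl]-3-(triisopropylsilyloxy)cyclobut-2-en-1-one | O=C1C(CC2=C(OC)C=C(OC)C(C)(C)C2=O)=C(O[Si](C(C)C)(C(C)C)C(C)C)C1C(=C)OCC=C(C)C | intermediate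
15 | dienylketene, 2-[(ring B)methyl]-5-(3-methylbut-2-enyloxy)-3-(triisopropylsilyloxy)hexa-1,3,5-trien-1-one, ketene-bearing carbon and prenyloxyvinyl group cis on the central double bond | O=C=C(CC1=C(OC)C=C(OC)C(C)(C)C1=O)/C(O[Si](C(C)C)(C(C)C)C(C)C)=C\C(=C)OCC=C(C)C | intermediate
16 | cyclohexadienone tautomer, 2-[(ring B)methyl]-5-(3-methylbut-2-enyloxy)-3-(triisopropylsilyloxy)cyclohexa-2,4-dien-1-one | O=C1CC(OCC=C(C)C)=CC(O[Si](C(C)C)(C(C)C)C(C)C)=C1CC1=C(OC)C=C(OC)C(C)(C)C1=O | intermediate
17 | 2-[(2,4-dimethoxy-5,5-dimethyl-6-oxocyclohexa-1,3-dien-1-yl)methyl]-5-(3-methylbut-2-enyloxy)-3-(triisopropylsilyloxy)phenol | Oc1cc(OCC=C(C)C)cc(O[Si](C(C)C)(C(C)C)C(C)C)c1CC1=C(OC)C=C(OC)C(C)(C)C1=O | intermediate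
18 | benzoyl chloride | O=C(Cl)c1ccccc1 | starting material
19 | bromomagnesium phenoxide of 17 | Br[Mg]Oc1cc(OCC=C(C)C)cc(O[Si](C(C)C)(C(C)C)C(C)C)c1CC1=C(OC)C=C(OC)C(C)(C)C1=O | intermediate
20 | [2-hydroxy-3-[(2,4-dimethoxy-5,5-dimethyl-6-oxocyclohexa-1,3-dien-1-yl)methyl]-6-(3-methylbut-2-enyloxy)-4-(triisopropylsilyloxy)phenyl](phenyl)methanone | Oc1c(C(=O)c2ccccc2)c(OCC=C(C)C)cc(O[Si](C(C)C)(C(C)C)C(C)C)c1CC1=C(OC)C=C(OC)C(C)(C)C1=O | intermediate
21 | [2-hydroxy-3-[(2,4-dihydroxy-3,3-dimethyl-6-oxocyclohexa-1,4-dien-1-yl)methyl]-6-(3-methylbut-2-enyloxy)-4-(triisopropylsilyloxy)phenyl](phenyl)methanone | Oc1c(C(=O)c2ccccc2)c(OCC=C(C)C)cc(O[Si](C(C)C)(C(C)C)C(C)C)c1CC1=C(O)C(C)(C)C(O)=CC1=O | intermediate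
22 | isobutyric acid (2-methylpropanoic acid) | CC(C)C(=O)O | starting material
23 | enol isobutyrate of 21 (ester on the ring B oxygen next to the gem-dimethyl carbon, on the side of the free CH) | Oc1c(C(=O)c2ccccc2)c(OCC=C(C)C)cc(O[Si](C(C)C)(C(C)C)C(C)C)c1CC1=C(O)C(C)(C)C(OC(=O)C(C)C)=CC1=O | intermediate
24 | 6-O-triisopropylsilyl sarothralin ([2-hydroxy-3-[[2,6-dihydroxy-3,3-dimethyl-5-(2-methylpropanoyl)-4-oxocyclohexa-1,5-dien-1-yl]methyl]-6-(3-methylbut-2-enyloxy)-4-(triisopropylsilyloxy)phenyl](phenyl)methanone) | Oc1c(C(=O)c2ccccc2)c(OCC=C(C)C)cc(O[Si](C(C)C)(C(C)C)C(C)C)c1CC1=C(O)C(C)(C)C(=O)C(C(=O)C(C)C)=C1O | intermediate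
25 | sarothralin | CC(C)=CCOc1cc(O)c(CC2=C(O)C(C)(C)C(=O)C(C(=O)C(C)C)=C2O)c(O)c1C(=O)c1ccccc1 | target

Total step count: 11. Longest linear sequence: 10 (steps 1 to 5, then 7 to 11); step 6 is the one-step side branch.

Steps most likely to fail

Step 7, the benzannulation. The alkoxy-substituted cyclobutenone may open to the vinylketene only slowly. Prolonged heating would then let a [3,3] shift of the prenyl enol ether, or acylation of the product phenol by the ketene, overtake the annulation. The fallback makes the same vinylketene without heat; it sets out from prenol 11 and comes back at 17. Acid-catalysed alkoxy exchange of 11 with commercial methyl (E)-3-methoxybut-2-enoate (pyridinium p-toluenesulfonate, toluene, methanol distilled off) should give methyl (E)-3-(3-methylbut-2-enyloxy)but-2-enoate F1. Saponification (KOH, MeOH/H2O) should give (E)-3-(3-methylbut-2-enyloxy)but-2-enoic acid F2, and 1-chloro-N,N,2-trimethylprop-1-en-1-amine in CH2Cl2 should give (E)-3-(3-methylbut-2-enyloxy)but-2-enoyl chloride F3 under neutral conditions. Slow addition of Et3N to F3 and 9 in toluene at 0 °C should release vinylketene 13 by 1,4-dehydrochlorination. Siloxyalkyne 9 should trap it as 14 at or below rt, and brief warming to 80 °C should carry 14 through 15 and 16 to 17.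

Step 5, the siloxyalkyne. During the oxidation period at 0 °C the acetylide or the lithium peroxide may attack the ring B dienone, or the oxidation may stall. The fallback builds the ynolate by ester homologation instead of alkyne oxidation; it sets out from filicinic acid 3 and comes back at 9 through ynolate 8. C-alkylation of 3 with ethyl bromoacetate (KOH, H2O/MeOH) should give ethyl 2-(2,4-dihydroxy-3,3-dimethyl-6-oxocyclohexa-1,4-dien-1-yl)acetate F4. Me2SO4 and K2CO3 in acetone should give ethyl 2-(2,4-dimethoxy-5,5-dimethyl-6-oxocyclohexa-1,3-dien-1-yl)acetate F5. Kowalski homologation (CH2Br2 and lithium 2,2,6,6-tetramethylpiperidide, THF, −78 °C; then n-BuLi, −78 °C to rt) should pass through 1,1-dibromo-3-(2,4-dimethoxy-5,5-dimethyl-6-oxocyclohexa-1,3-dien-1-yl)propan-2-one F6 as its lithium enolate. Bromine–lithium exchange at −78 °C is expected to be faster than addition to the flanked ring B carbonyl, and rearrangement should give lithium ynolate 8, silylated with i-Pr3SiCl to 9.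

Step 8, the benzoylation. The phenoxide may be acylated on oxygen in place of the crowded ortho carbon between two oxygens. The fallback brings in the carbon with a small electrophile and adds the phenyl group afterwards; it sets out from 17 and comes back at 20. Magnesium-mediated ortho-formylation (MgCl2, Et3N, paraformaldehyde, THF, reflux) should give 2-hydroxy-3-[(2,4-dimethoxy-5,5-dimethyl-6-oxocyclohexa-1,3-dien-1-yl)methyl]-6-(3-methylbut-2-enyloxy)-4-(triisopropylsilyloxy)benzaldehyde F7. PhMgBr (2 equiv, THF, −78 °C) should add to the aldehyde in preference to the hindered ring B carbonyl and give the racemic diaryl carbinol F8. MnO2 (CH2Cl2, rt) should oxidise the benzylic alcohol to benzophenone 20.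

Further compounds
F1 | step 7 | methyl (E)-3-(3-methylbut-2-enyloxy)but-2-enoate | COC(=O)/C=C(\C)OCC=C(C)C
F2 | step 7 | (E)-3-(3-methylbut-2-enyloxy)but-2-enoic acid | OC(=O)/C=C(\C)OCC=C(C)C
F3 | step 7 | (E)-3-(3-methylbut-2-enyloxy)but-2-enoyl chloride | ClC(=O)/C=C(\C)OCC=C(C)C
F4 | step 5 | ethyl 2-(2,4-dihydroxy-3,3-dimethyl-6-oxocyclohexa-1,4-dien-1-yl)acetate | CCOC(=O)CC1=C(O)C(C)(C)C(O)=CC1=O
F5 | step 5 | ethyl 2-(2,4-dimethoxy-5,5-dimethyl-6-oxocyclohexa-1,3-dien-1-yl)acetate | CCOC(=O)CC1=C(OC)C=C(OC)C(C)(C)C1=O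
F6 | step 5 | 1,1-dibromo-3-(2,4-dimethoxy-5,5-dimethyl-6-oxocyclohexa-1,3-dien-1-yl)propan-2-one | BrC(Br)C(=O)CC1=C(OC)C=C(OC)C(C)(C)C1=O
F7 | step 8 | 2-hydroxy-3-[(2,4-dimethoxy-5,5-dimethyl-6-oxocyclohexa-1,3-dien-1-yl)methyl]-6-(3-methylbut-2-enyloxy)-4-(triisopropylsilyloxy)benzaldehyde | Oc1c(C=O)c(OCC=C(C)C)cc(O[Si](C(C)C)(C(C)C)C(C)C)c1CC1=C(OC)C=C(OC)C(C)(C)C1=O
F8 | step 8 | racemic 2-[hydroxy(phenyl)methyl]-6-[(2,4-dimethoxy-5,5-dimethyl-6-oxocyclohexa-1,3-dien-1-yl)methyl]-3-(3-methylbut-2-enyloxy)-5-(triisopropylsilyloxy)phenol | Oc1c(C(O)c2ccccc2)c(OCC=C(C)C)cc(O[Si](C(C)C)(C(C)C)C(C)C)c1CC1=C(OC)C=C(OC)C(C)(C)C1=O
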